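## Retrosynthetic overview

1. Target ⇐ hydroquinone unmasking and Markovnikov hydration of the C13 exocyclic alkene of a tricyclic 19,20-lactone.
2. Tricyclic lactone ⇐ one operation on a ring A spiro-epoxide: Cp2TiCl opens the epoxide to the C10 radical, rings B and C close (C10–C9, C8–C14), and the freed C20–O lactonizes onto C19.
3. Spiro-epoxide ⇐ ring A ketone ⇐ conjugate addition of the aryl-diene side chain to an enantioenriched 3-silyloxycyclohexenecarboxylate, then enolate methylation (C5 first, then C4).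
4. Side chain ⇐ geranyl arene (1,4-dimethoxybenzene + geranyl bromide) by allylic oxidation, methylenation and hydrozirconation–iodination.
5. Ring order: A (purchased six-membered ring), then B + C + lactone together.

Assumption: positions carry terpenoid numbering (C15 = benzylic CH2, C16 = methyl on C13, C17 = methyl on C8, C18 = methyl on C4, C19 = lactone carbonyl, C20 = lactone CH2), and methyl 3-oxocyclohex-1-ene-1-carboxylate is taken as a purchasable building block.

## Route

Step 1
Reactants: 1 1,4-dimethoxybenzene; 2 geranyl bromide, (2E)-1-bromo-3,7-dimethylocta-2,6-diene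
Product: 4 2-[(2E)-3,7-dimethylocta-2,6-dien-1-yl]-1,4-dimethoxybenzene, via 2,5-dimethoxyphenyllithium 3 (not isolated)
Conditions: n-BuLi, TMEDA, THF, 0 °C; then CuBr·SMe2 (10 mol %), 2, −78 → 0 °C
Reagents that add atoms: none
Why: Directed ortho-lithiation gives the aryllithium, and copper catalysis steers it to SN2 (not SN2') allylation of geranyl bromide with the E-alkene retained; no stereocentre is formed.

Step 2
Reactants: 4 2-[(2E)-3,7-dimethylocta-2,6-dien-1-yl]-1,4-dimethoxybenzene
Product: 6 (2E,6E)-8-(2,5-dimethoxyphenyl)-2,6-dimethylocta-2,6-dienal, via allylic alcohol 5 (not isolated)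
Conditions: SeO2 (20 mol %), t-BuOOH, salicylic acid (10 mol %), CH2Cl2, rt; then MnO2, CH2Cl2, rt
Reagents that add atoms: tert-butyl hydroperoxide, CC(C)(C)OO
Why: Sharpless–Umbreit allylic oxidation (ene reaction, then [2,3]-shift) attacks the E-methyl of the less hindered terminal alkene, and MnO2 oxidizes only the allylic alcohol, so the enal is E.

Step 3
Reactants: 6 (2E,6E)-8-(2,5-dimethoxyphenyl)-2,6-dimethylocta-2,6-dienal
Product: 7 2-[(2E,6E)-3,7-dimethylnona-2,6,8-trien-1-yl]-1,4-dimethoxybenzene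
Conditions: Ph3PCH3Br, KOt-Bu, THF, 0 °C → rt
Reagents that add atoms: methyltriphenylphosphonium bromide, C[P+](c1ccccc1)(c1ccccc1)c1ccccc1.[Br-]
Why: Wittig methylenation of the enal gives the 2-methyl-1,3-diene and leaves both E-trisubstituted alkenes untouched.

Step 4
Reactants: 7 2-[(2E,6E)-3,7-dimethylnona-2,6,8-trien-1-yl]-1,4-dimethoxybenzene
Product: 9 2-[(2E,6E)-9-iodo-3,7-dimethylnona-2,6-dien-1-yl]-1,4-dimethoxybenzene, via alkylzirconocene chloride 8 (not isolated)
Conditions: Cp2Zr(H)Cl, THF, rt; then I2, 0 °C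
Reagents that add atoms: iodine, II
Why: Hydrozirconation adds Zr–H only across the monosubstituted terminal vinyl of the diene (zirconium on the terminal carbon), and iodinolysis of the C–Zr bond gives the primary homoallylic iodide.

Step 5
Reactants: 10 methyl 3-oxocyclohex-1-ene-1-carboxylate
Product: 12 methyl (3S)-3-(triethylsilyloxy)cyclohex-1-ene-1-carboxylate, via allylic alcohol 11 (not isolated)
Conditions: (R)-2-methyl-CBS-oxazaborolidine (10 mol %), BH3·SMe2, THF, −20 °C; MeOH quench; then Et3SiCl, imidazole, DMF, rt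
Reagents that add atoms: chlorotriethylsilane, CC[Si](Cl)(CC)CC
Why: Corey–Bakshi–Shibata reduction delivers hydride to one face of the enone carbonyl (alkenyl arm as the large group), setting the (S)-carbinol that later steers C5, and the alcohol is silylated in the same pot.

Step 6
Reactants: 9 2-[(2E,6E)-9-iodo-3,7-dimethylnona-2,6-dien-1-yl]-1,4-dimethoxybenzene; 12 methyl (3S)-3-(triethylsilyloxy)cyclohex-1-ene-1-carboxylate
Product: 16 methyl (1S,2S,3S)-2-[(3E,7E)-9-(2,5-dimethoxyphenyl)-3,7-dimethylnona-3,7-dien-1-yl]-1-methyl-3-(triethylsilyloxy)cyclohexane-1-carboxylate, via alkylmagnesium iodide 13 (not isolated), via silyl ketene acetal 14 (not isolated), via lithium enolate 15 (not isolated)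
Conditions: 9, Mg, THF, rt; then CuBr·SMe2 (20 mol %), LiCl, Me3SiCl, 12, THF, −78 → −30 °C; MeLi, 0 °C; MeI, DMPU, −78 → 0 °C
Reagents that add atoms: iodomethane, CI
Why: Copper-catalysed, Me3SiCl-accelerated conjugate addition of the Grignard reagent occurs anti to the allylic silyloxy group (sets C5), and after MeLi cleavage of the silyl ketene acetal the ester enolate is methylated on the face opposite the new side chain (sets quaternary C4 with the ester cis to the chain).

Step 7
Reactants: 16 methyl (1S,2S,3S)-2-[(3E,7E)-9-(2,5-dimethoxyphenyl)-3,7-dimethylnona-3,7-dien-1-yl]-1-methyl-3-(triethylsilyloxy)cyclohexane-1-carboxylate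
Product: 18 methyl (1S,2S)-2-[(3E,7E)-9-(2,5-dimethoxyphenyl)-3,7-dimethylnona-3,7-dien-1-yl]-1-methyl-3-oxocyclohexane-1-carboxylate, via secondary alcohol 17 (not isolated)
Conditions: HF·pyridine, THF, 0 °C; then Dess–Martin periodinane, pyridine, CH2Cl2, 0 °C → rt
Reagents that add atoms: none
Why: Fluoride desilylation and buffered Dess–Martin oxidation give the C10 ketone without enolizing (epimerizing) C5; the carbinol centre has done its steering job and is erased.

Step 8
Reactants: 18 methyl (1S,2S)-2-[(3E,7E)-9-(2,5-dimethoxyphenyl)-3,7-dimethylnona-3,7-dien-1-yl]-1-methyl-3-oxocyclohexane-1-carboxylate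
Product: 19 methyl (4S,5S)-4-[(3E,7E)-9-(2,5-dimethoxyphenyl)-3,7-dimethylnona-3,7-dien-1-yl]-5-methyl-1-oxaspiro[2.5]octane-5-carboxylate (both spiro epimers)
Conditions: Me3S+ I−, KN(SiMe3)2, THF, −10 °C → rt
Reagents that add atoms: trimethylsulfonium iodide, C[S+](C)C.[I-]
Why: Corey–Chaykovsky methylene transfer adds fast to the ketone at low temperature, so C5 is not epimerized; the spiro configuration does not matter because the next step turns this carbon into a radical.

Step 9 (key step)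
Reactants: 19 methyl (4S,5S)-4-[(3E,7E)-9-(2,5-dimethoxyphenyl)-3,7-dimethylnona-3,7-dien-1-yl]-5-methyl-1-oxaspiro[2.5]octane-5-carboxylate
Product: 21 15-(2,5-dimethoxyphenyl)isocopal-13(16)-eno-19,20-lactone (ring stereocentres as in the target), via hydroxy ester 20 (not isolated)
Conditions: Cp2TiCl2 (2.5 equiv), Mn dust, THF, rt, slow addition of 19 at high dilution; aq. HCl work-up; then PPTS (cat.), PhH, 50 °C
Reagents that add atoms: none
Why: Proposed new method: Cp2TiCl (trivalent titanium) opens the spiro-epoxide at the more substituted carbon to give the tertiary C10 radical bearing CH2O–Ti, which closes rings B and C by two 6-endo additions through chair-like transition states on the E,E-diene (trans-anti-trans; C10, C9, C8 and C14 set relative to C5), the C13 radical is trapped by a second Cp2TiCl and loses β-hydride to the exocyclic alkene, and the axial C20 alcohol lactonizes onto the syn-axial C19 ester; the closest known reaction is the Nugent–RajanBabu epoxide opening as used in titanocene-mediated radical cyclizations of epoxypolyprenes.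

Step 10
Reactants: 21 15-(2,5-dimethoxyphenyl)isocopal-13(16)-eno-19,20-lactone
Product: 22 13α-hydroxy-15-(2,5-dimethoxyphenyl)isocopalano-19,20-lactone (strongylophorine-8 dimethyl ether)
Conditions: Mn(dpm)3 (manganese tris(dipivaloylmethanate), 10 mol %), PhSiH3, O2 (1 atm), i-PrOH/CH2Cl2, 0 °C
Reagents that add atoms: dioxygen, O=O
Why: Mukaiyama hydration (metal-hydride hydrogen-atom transfer) turns the only remaining alkene into the tertiary C13 radical, which takes O2 from the α-face opposite the axial C8 methyl, giving the equatorial 13α-alcohol with the axial β-methyl.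

Step 11
Reactants: 22 13α-hydroxy-15-(2,5-dimethoxyphenyl)isocopalano-19,20-lactone
Product: 24 strongylophorine-8, via benzoquinone 23 (not isolated)
Conditions: (NH4)2Ce(NO3)6, MeCN/H2O, 0 °C; then Na2S2O4, H2O/EtOAc, rt
Reagents that add atoms: water, O
Why: Oxidative demethylation by tetravalent cerium gives the benzoquinone (its oxygens come from water), and dithionite reduces it to the hydroquinone; no stereocentre is touched.

## Compound list

1 | 1,4-dimethoxybenzene | COc1ccc(OC)cc1 | starting material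
2 | geranyl bromide, (2E)-1-bromo-3,7-dimethylocta-2,6-diene | CC(C)=CCC/C(C)=C/CBr | starting material
3 | 2,5-dimethoxyphenyllithium | COc1ccc(OC)c([Li])c1 | intermediate
4 | 2-[(2E)-3,7-dimethylocta-2,6-dien-1-yl]-1,4-dimethoxybenzene | COc1ccc(OC)c(C/C=C(\C)CCC=C(C)C)c1 | intermediate
5 | (2E,6E)-8-(2,5-dimethoxyphenyl)-2,6-dimethylocta-2,6-dien-1-ol | COc1ccc(OC)c(C/C=C(\C)CC/C=C(\C)CO)c1 | intermediate
6 | (2E,6E)-8-(2,5-dimethoxyphenyl)-2,6-dimethylocta-2,6-dienal | COc1ccc(OC)c(C/C=C(\C)CC/C=C(\C)C=O)c1 | intermediate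
7 | 2-[(2E,6E)-3,7-dimethylnona-2,6,8-trien-1-yl]-1,4-dimethoxybenzene | COc1ccc(OC)c(C/C=C(\C)CC/C=C(\C)C=C)c1 | intermediate
8 | chlorobis(cyclopentadienyl)[(3E,7E)-9-(2,5-dimethoxyphenyl)-3,7-dimethylnona-3,7-dien-1-yl]zirconium | COc1ccc(OC)c(C/C=C(\C)CC/C=C(\C)CC[Zr](Cl)(C2C=CC=C2)C2C=CC=C2)c1 | intermediate
9 | 2-[(2E,6E)-9-iodo-3,7-dimethylnona-2,6-dien-1-yl]-1,4-dimethoxybenzene | COc1ccc(OC)c(C/C=C(\C)CC/C=C(\C)CCI)c1 | intermediate
10 | methyl 3-oxocyclohex-1-ene-1-carboxylate | COC(=O)C1=CC(=O)CCC1 | starting material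
11 | methyl (3S)-3-hydroxycyclohex-1-ene-1-carboxylate | O[C@H]1CCCC(C(=O)OC)=C1 | intermediate
12 | methyl (3S)-3-(triethylsilyloxy)cyclohex-1-ene-1-carboxylate | CC[Si](CC)(CC)O[C@H]1CCCC(C(=O)OC)=C1 | intermediate
13 | [(3E,7E)-9-(2,5-dimethoxyphenyl)-3,7-dimethylnona-3,7-dien-1-yl]magnesium iodide | COc1ccc(OC)c(C/C=C(\C)CC/C=C(\C)CC[Mg]I)c1 | intermediate
14 | methyl trimethylsilyl ketene acetal of the (2S,3S)-conjugate adduct (ketene acetal geometry not defined) | CC[Si](CC)(CC)O[C@H]1CCCC(=C(OC)O[Si](C)(C)C)[C@@H]1CC/C(C)=C/CC/C(C)=C/Cc1cc(OC)ccc1OC | intermediate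
15 | lithium ester enolate of the (2S,3S)-conjugate adduct | CC[Si](CC)(CC)O[C@H]1CCCC(=C(OC)O[Li])[C@@H]1CC/C(C)=C/CC/C(C)=C/Cc1cc(OC)ccc1OC | intermediate
16 | methyl (1S,2S,3S)-2-[(3E,7E)-9-(2,5-dimethoxyphenyl)-3,7-dimethylnona-3,7-dien-1-yl]-1-methyl-3-(triethylsilyloxy)cyclohexane-1-carboxylate | CC[Si](CC)(CC)O[C@H]1CCC[C@](C)(C(=O)OC)[C@@H]1CC/C(C)=C/CC/C(C)=C/Cc1cc(OC)ccc1OC | intermediate
17 | methyl (1S,2S,3S)-2-[(3E,7E)-9-(2,5-dimethoxyphenyl)-3,7-dimethylnona-3,7-dien-1-yl]-3-hydroxy-1-methylcyclohexane-1-carboxylate | O[C@H]1CCC[C@](C)(C(=O)OC)[C@@H]1CC/C(C)=C/CC/C(C)=C/Cc1cc(OC)ccc1OC | intermediate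
18 | methyl (1S,2S)-2-[(3E,7E)-9-(2,5-dimethoxyphenyl)-3,7-dimethylnona-3,7-dien-1-yl]-1-methyl-3-oxocyclohexane-1-carboxylate | O=C1CCC[C@](C)(C(=O)OC)[C@@H]1CC/C(C)=C/CC/C(C)=C/Cc1cc(OC)ccc1OC | intermediate
19 | methyl (4S,5S)-4-[(3E,7E)-9-(2,5-dimethoxyphenyl)-3,7-dimethylnona-3,7-dien-1-yl]-5-methyl-1-oxaspiro[2.5]octane-5-carboxylate (both spiro epimers; spiro carbon left undefined) | COC(=O)[C@@]1(C)CCCC2(CO2)[C@H]1CC/C(C)=C/CC/C(C)=C/Cc1cc(OC)ccc1OC | intermediate
20 | methyl 15-(2,5-dimethoxyphenyl)-20-hydroxyisocopal-13(16)-en-19-oate (trans-anti-trans tricycle, ring stereocentres as in the target) | C[C@@]12CC[C@@H]3[C@](CO)(CCC[C@]3(C)C(=O)OC)[C@H]1CCC(=C)[C@H]2Cc1cc(OC)ccc1OC | intermediate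
21 | 15-(2,5-dimethoxyphenyl)isocopal-13(16)-eno-19,20-lactone (ring stereocentres as in the target) | C[C@@]12CC[C@@H]3[C@]4(CCC[C@]3(C)C(=O)OC4)[C@H]1CCC(=C)[C@H]2Cc1cc(OC)ccc1OC | intermediate
22 | (4S,5R,8R,9S,10S,13S,14S)-13-hydroxy-15-(2,5-dimethoxyphenyl)isocopalano-19,20-lactone (strongylophorine-8 dimethyl ether) | C[C@@]12CC[C@@H]3[C@]4(CCC[C@]3(C)C(=O)OC4)[C@H]1CC[C@](C)(O)[C@H]2Cc1cc(OC)ccc1OC | intermediate
23 | (4S,5R,8R,9S,10S,13S,14S)-13-hydroxy-15-(3,6-dioxocyclohexa-1,4-dien-1-yl)isocopalano-19,20-lactone (the benzoquinone) | C[C@@]12CC[C@@H]3[C@]4(CCC[C@]3(C)C(=O)OC4)[C@H]1CC[C@](C)(O)[C@H]2CC1=CC(=O)C=CC1=O | intermediate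
24 | strongylophorine-8, (4S,5R,8R,9S,10S,13S,14S) in terpenoid numbering | C[C@@]12CC[C@@H]3[C@]4(CCC[C@]3(C)C(=O)OC4)[C@H]1CC[C@](C)(O)[C@H]2Cc1cc(O)ccc1O | target

## Step count and risks

Total step count: 11. Longest linear sequence: 10 (steps 1–4, then 6–11); step 5 is the only step of the short branch.

The three steps most likely to fail:

Step 9 (radical bicyclization). The hindered C10 radical may be reduced by a second Cp2TiCl to an allylic alcohol before it cyclizes. The fallback sets out from 19 and changes from radical to cationic initiation: MeAlCl2 in CH2Cl2 at −78 °C ionizes the spiro-epoxide to the tertiary C10 cation, rings B and C close by cation–olefin cyclization, and proton loss gives mainly the endocyclic alkene. After acidic work-up and lactonization this is 15-(2,5-dimethoxyphenyl)isocopal-12-eno-19,20-lactone F1. Under the conditions of step 10, hydrogen-atom transfer to C12 gives the same C13 radical, so the fallback comes back to the route at 22.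

Step 6 (conjugate addition with enolate methylation). The trisubstituted, γ-silyloxy enoate may react sluggishly with the catalytic copper/Grignard system, or the one-pot enolate methylation may fail. The fallback sets out from 9 and 12 and separates the two events. Iodine–lithium exchange of 9 with t-BuLi and conversion to the stoichiometric organocopper–BF3 reagent (CuI·PBu3, BF3·OEt2, Et2O, −78 °C) adds to 12 and gives, after isolation, methyl (2S,3S)-2-[(3E,7E)-9-(2,5-dimethoxyphenyl)-3,7-dimethylnona-3,7-dien-1-yl]-3-(triethylsilyloxy)cyclohexane-1-carboxylate F2 as a mixture at C1. Kinetic deprotonation with LiN(i-Pr)2 and methylation with MeI then returns to the route at 16.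

Step 2 (SeO2 allylic oxidation). The two trisubstituted alkenes may not be differentiated well enough. The fallback sets out from 4 and rebuilds the oxidized terminus instead of oxidizing a C–H bond:
- NBS in THF/H2O adds to the terminal alkene to give (6E)-3-bromo-8-(2,5-dimethoxyphenyl)-2,6-dimethyloct-6-en-2-ol F3.
- K2CO3 in MeOH closes it to 3-[(3E)-5-(2,5-dimethoxyphenyl)-3-methylpent-3-en-1-yl]-2,2-dimethyloxirane F4.
- H5IO6 cleaves the epoxide to (4E)-6-(2,5-dimethoxyphenyl)-4-methylhex-4-enal F5.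
- E-selective Wittig olefination with Ph3P=C(CH3)CO2Et gives ethyl (2E,6E)-8-(2,5-dimethoxyphenyl)-2,6-dimethylocta-2,6-dienoate F6.
- i-Bu2AlH reduction gives the allylic alcohol, so the fallback comes back to the route at 5, which MnO2 oxidizes to 6 as in step 2.

Further compounds
F1 | step 9 | 15-(2,5-dimethoxyphenyl)isocopal-12-eno-19,20-lactone | C[C@@]12CC[C@@H]3[C@]4(CCC[C@]3(C)C(=O)OC4)[C@H]1CC=C(C)[C@H]2Cc1cc(OC)ccc1OC
F2 | step 6 | methyl (2S,3S)-2-[(3E,7E)-9-(2,5-dimethoxyphenyl)-3,7-dimethylnona-3,7-dien-1-yl]-3-(triethylsilyloxy)cyclohexane-1-carboxylate (C1 epimers) | CC[Si](CC)(CC)O[C@H]1CCCC(C(=O)OC)[C@@H]1CC/C(C)=C/CC/C(C)=C/Cc1cc(OC)ccc1OC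
F3 | step 2 | (6E)-3-bromo-8-(2,5-dimethoxyphenyl)-2,6-dimethyloct-6-en-2-ol (racemic) | COc1ccc(OC)c(C/C=C(\C)CCC(Br)C(C)(C)O)c1
F4 | step 2 | 3-[(3E)-5-(2,5-dimethoxyphenyl)-3-methylpent-3-en-1-yl]-2,2-dimethyloxirane (racemic) | COc1ccc(OC)c(C/C=C(\C)CCC2OC2(C)C)c1
F5 | step 2 | (4E)-6-(2,5-dimethoxyphenyl)-4-methylhex-4-enal | COc1ccc(OC)c(C/C=C(\C)CCC=O)c1
F6 | step 2 | ethyl (2E,6E)-8-(2,5-dimethoxyphenyl)-2,6-dimethylocta-2,6-dienoate | COc1ccc(OC)c(C/C=C(\C)CC/C=C(\C)C(=O)OCC)c1
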